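Millimoles per litre are the currency here: each one of reagent consumed ends as one of target, once intermediate A has passed on. Crystals count as target, so they stay out of the balance.

- Wednesday's: substrate 0.050 M; reagent 0.0450 M; time 10 h
- Tuesday's: substrate 0.050 M; reagent 0.0900 M; time 10 h

    substrate + reagent → intermediate A (k1 = 2.11 L mol⁻¹ min⁻¹)
    intermediate A → target (k2 = 0.0162 min⁻¹)
    substrate ⇌ intermediate B (K3 = 0.43, k3 = 0.0113 min⁻¹)
    intermediate B → side product (k4 = 0.0273 min⁻¹)
    crystals ⇌ target, rate k5*(cs5 - [target]) while solid is left; crystals form when [target] > cs5 (cs5 = 23 mM, k5 = 0.147 min⁻¹)

- what is said of target includes crystals
- crystals is a solid; its amount is given per volume of the solution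
- run time (Wednesday's): 10 h

* which of the two there is more of at the end, Wednesday's (target / side product)
* which of the two there is more of at the end, Tuesday's (target / side product)
* final target, as a percentage of the substrate charged, in Wednesday's
* final target, as a percentage of the substrate charged, in Tuesday's

**What can happen to substrate?** It has two exits. Reagent takes it, at k1 times the reagent level. Or it slips into intermediate B, which returns at 0.0263 min⁻¹ or goes on to side product at 0.0273 min⁻¹.

**What is the net leak?** With intermediate B held at a low steady level, the forward rate times the share that goes on gives 0.00576 min⁻¹.

**Reduce it to one number.** Divide the leak by k1. This gives 2.73 mM, the break-even level, the reagent concentration at which the two exits run equally fast. Reagent level over break-even level is the selectivity factor.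

**But reagent falls. Doesn't that spoil it?** No. Divide one rate by the other and time cancels. Following the fraction of reagent left, side product formed = break-even level × ln(reagent charged / reagent left). Substrate consumed is reagent consumed plus that side product.

**Tuesday's?** As a first guess, Tuesday's reagent left is 40.0 mM. That gives 2.21 mM of side product. Adding this back to the reagent left gives a second pass of 2.07 mM of side product. So I say 95.9 % target, and more of target.

**Wednesday's has less reagent than substrate. Now what?** Wednesday's reagent is 5.00 mM short of its substrate. That gap has to go by the leak or stay as substrate. I try reagent left equal to the break-even level. The balance then consumes 49.9 mM of substrate against 50 mM charged. The trial closes, so I say 84.5 % target, and more of target.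

**Is there time?** At that reagent level in Wednesday's the exits are equal, so I reckon substrate's half-life at 1.00 h. The run lasts ten times that. Intermediate A's half-life of 0.71 h is also shorter than the run.

The forecast gave 85 % (81 % to 88 %) for Wednesday's and 95.5 % (93.5 % to 97 %) for Tuesday's, target ahead in both, holding that “Ten hours is long enough for intermediate A to convert fully”.

The simulation gives 84.6 % on Wednesday's and 95.8 % on Tuesday's, with target ahead in both.

The difference in reagent is the main reason Tuesday's ends higher: with that difference taken away, Tuesday's target falls from 95.8 % to 84.6 %. Wednesday's ends with 5.99 % of its reagent, which is 2.70 mM, close to the break-even level. Tuesday's ends with 42.1 mM of reagent, far above it. A further flask, like Wednesday's but with 0.030 M of substrate, gets the same two passes: 3.00 mM, then 2.50 mM, or 8.33 % of its substrate. That flask ends with 8.56 % as side product.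

Its constants belong to no real substance; the run is a simulation.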